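**Plan**
Cuts: the C6–O protecting group comes off first. Then O1–C8a is cut, which opens the pyran ring, and then C4–C4a, which separates the arene from the terpenoid chain. The resulting vinyl carbinol is traced back to an allylic alcohol.
Enabling feature: in the pyran ring, O1 is the only bridge between the quaternary C2 and the benzene carbon C8a. The ring can therefore be closed from the arene side with all four bonds of C2 left alone and no positive charge near the C3', C7' and C11' alkenes.
Forward: geranylgeraniol gives the (R)-vinyl carbinol in three steps, and 2,5-dimethylresorcinol gives a chloroaryl triflate in three steps. Hydroboration and B-alkyl Suzuki coupling join C4 to C4a, palladium-catalysed etherification closes the pyran (the only ring made), and deprotection follows.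
Stereochemistry: C2 is set once, by Sharpless epoxidation with D-(−)-diethyl tartrate, and its C–O bond is never broken afterwards. The E alkenes come with the starting terpenol.

Key step: step 8

Assumption: commercial geranylgeraniol is taken as all-E material, and borane 9 is drawn with a free hydroxyl because any O–B bond made by excess 9-BBN is hydrolysed by the aqueous base of the coupling.

Step 1
Reactants: 1 (2E,6E,10E)-geranylgeraniol
Product: 2 (2R,3R)-2,3-epoxygeranylgeraniol = [(2R,3R)-3-methyl-3-[(3E,7E)-4,8,12-trimethyltrideca-3,7,11-trien-1-yl]oxiran-2-yl]methanol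
Conditions: Ti(OiPr)4 (10 mol %), D-(−)-diethyl tartrate (12 mol %), t-BuOOH (2 equiv, decane), 4 Å MS, CH2Cl2, −20 °C
Reagents that add atoms: tert-butyl hydroperoxide, CC(C)(C)OO
Why: The Katsuki–Sharpless asymmetric epoxidation reacts only at the alkene next to the hydroxyl, and for (E)-allylic alcohols of the geraniol type the D-(−)-tartrate catalyst is the one assigned to the (2R,3R)-epoxide, which fixes the future C2.

Step 2
Reactants: 2 (2R,3R)-2,3-epoxygeranylgeraniol
Product: 3 (2S,3R)-2-(iodomethyl)-3-methyl-3-[(3E,7E)-4,8,12-trimethyltrideca-3,7,11-trien-1-yl]oxirane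
Conditions: I2, PPh3, imidazole, Et2O–MeCN, 0 °C, dark
Reagents that add atoms: iodine, II
Why: The Appel-type (Garegg–Samuelsson) iodination exchanges the primary hydroxyl under buffered conditions that leave the epoxide, both stereocentres (the C2 descriptor changes by ranking only) and the alkenes untouched.

Step 3
Reactants: 3 epoxy iodide
Product: 4 (R)-geranyllinalool = (3R,6E,10E)-3,7,11,15-tetramethylhexadeca-1,6,10,14-tetraen-3-ol
Conditions: activated Zn dust, EtOH, reflux; aq. NH4Cl work-up
Reagents that add atoms: none
Why: In this reductive opening of a 2,3-epoxy iodide, zinc reduces the C–I bond and beta-elimination breaks only the secondary C–O bond, so the tertiary C–O bond and its configuration pass unchanged into the vinyl carbinol.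

Step 4
Reactants: 5 2,5-dimethylresorcinol
Product: 6 3-hydroxy-2,5-dimethylphenyl trifluoromethanesulfonate
Conditions: Tf2O (1.0 equiv), pyridine, CH2Cl2, −40 to 0 °C
Reagents that add atoms: triflic anhydride, O=S(=O)(OS(=O)(=O)C(F)(F)F)C(F)(F)F
Why: The two hydroxyls of 5 are equivalent by symmetry, so O-sulfonylation with limiting anhydride can give only one monotriflate, which is separable from bis-triflate and recoverable 5.

Step 5
Reactants: 6 monotriflate
Product: 7 2-chloro-5-hydroxy-3,6-dimethylphenyl trifluoromethanesulfonate
Conditions: SO2Cl2 (1.05 equiv), CH2Cl2, 0 °C to rt, dark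
Reagents that add atoms: sulfuryl chloride, O=S(=O)(Cl)Cl
Why: In this electrophilic aromatic chlorination the free hydroxyl is the dominant director, and SO2Cl2 prefers its para position even when that position is flanked on both sides (as in the chlorination of 3,5-xylenol), which puts chlorine next to the triflate on the future C8a.

Step 6
Reactants: 7 chlorophenol triflate
Product: 8 2-chloro-5-(methoxymethoxy)-3,6-dimethylphenyl trifluoromethanesulfonate
Conditions: MOMCl, iPr2NEt, CH2Cl2, 0 °C to rt
Reagents that add atoms: chloromethyl methyl ether, COCCl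
Why: O-alkylation of the only remaining phenol gives a methoxymethyl acetal that tolerates the bases of steps 7 and 8 and is removable with mild acid.

Step 7
Reactants: 4 (R)-geranyllinalool; 8 chloroaryl triflate
Product: 10 (3R,6E,10E)-1-[2-chloro-5-(methoxymethoxy)-3,6-dimethylphenyl]-3,7,11,15-tetramethylhexadeca-6,10,14-trien-3-ol, via B-alkyl-9-BBN borane 9 (not isolated)
Conditions: 9-BBN-H (2 equiv), THF, 0 °C to rt; then 8, PdCl2(dppf) (5 mol %), aq. K3PO4 (3 M), THF–DMF, 60 °C
Reagents that add atoms: none
Why: Brown hydroboration with 9-BBN selects the monosubstituted alkene over the three trisubstituted ones and places boron on the terminal carbon, and the B-alkyl Suzuki–Miyaura coupling with the dppf catalyst then engages C–OTf, while the electron-rich C–Cl bond and the carbinol stereocentre stay spectators.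

Step 8
Reactants: 10 open-chain (R)-carbinol aryl chloride
Product: 11 (R)-beta-tocotrienol methoxymethyl ether = (2R)-6-(methoxymethoxy)-2,5,8-trimethyl-2-[(3E,7E)-4,8,12-trimethyltrideca-3,7,11-trien-1-yl]chromane
Conditions: Pd(OAc)2 (5 mol %), 2-di-tert-butylphosphino-2',4',6'-triisopropylbiphenyl (12 mol %), Cs2CO3 (1.5 equiv), toluene, 100 °C, argon
Reagents that add atoms: none
Why: Zerovalent palladium, formed when excess phosphine reduces Pd(OAc)2, inserts into C8a–Cl, Cs2CO3 removes the proton of the tertiary hydroxyl, and the alkoxide displaces chloride on divalent palladium. C–O reductive elimination from the seven-membered oxapalladacycle (Pd, C8a, C4a, C4, C3, C2, O1) contracts it to the six-membered pyran ring, a 6-exo type closure at the arene carbon. The closest known reaction is the Buchwald–Hartwig intramolecular etherification of aryl halides by tertiary alcohols, which gives 2,2-dialkylchromans. No stereocentre is created, and C2 stays (R) because only O–H and C8a–Cl are broken. The step needs alkoxide arylation to outrun beta-hydride elimination and Heck insertion, which the substrate secures because C2 carries no hydrogen and the nearest alkene is trisubstituted and reachable only through an eight-membered or larger ring. The bulky electron-rich ligand answers the electron-rich, doubly ortho-substituted chloride, whose ortho groups in turn favour reductive elimination, and the acetal is inert to carbonate.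

Step 9
Reactants: 11 (R)-beta-tocotrienol methoxymethyl ether
Product: 12 (R)-beta-tocotrienol = (2R)-2,5,8-trimethyl-2-[(3E,7E)-4,8,12-trimethyltrideca-3,7,11-trien-1-yl]chroman-6-ol
Conditions: p-TsOH·H2O (20 mol %), MeOH–THF, 40 °C, argon
Reagents that add atoms: none
Why: Acid-catalysed transacetalisation to methanol frees the phenol under conditions too mild to protonate the trisubstituted alkenes or ionise the C2–O1 bond, and argon protects the oxidisable chromanol.

**Compound list**
1 | (2E,6E,10E)-geranylgeraniol | CC(C)=CCC/C(C)=C/CC/C(C)=C/CC/C(C)=C/CO | starting material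
2 | (2R,3R)-2,3-epoxygeranylgeraniol | OC[C@H]1O[C@]1(C)CC/C=C(C)/CC/C=C(C)/CCC=C(C)C | intermediate
3 | (2S,3R)-2-(iodomethyl)-3-methyl-3-[(3E,7E)-4,8,12-trimethyltrideca-3,7,11-trien-1-yl]oxirane | IC[C@H]1O[C@]1(C)CC/C=C(C)/CC/C=C(C)/CCC=C(C)C | intermediate
4 | (R)-geranyllinalool | C=C[C@](C)(O)CC/C=C(C)/CC/C=C(C)/CCC=C(C)C | intermediate
5 | 2,5-dimethylresorcinol | Cc1cc(O)c(C)c(O)c1 | starting material
6 | 3-hydroxy-2,5-dimethylphenyl trifluoromethanesulfonate | Cc1cc(O)c(C)c(OS(=O)(=O)C(F)(F)F)c1 | intermediate
7 | 2-chloro-5-hydroxy-3,6-dimethylphenyl trifluoromethanesulfonate | Cc1cc(O)c(C)c(OS(=O)(=O)C(F)(F)F)c1Cl | intermediate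
8 | 2-chloro-5-(methoxymethoxy)-3,6-dimethylphenyl trifluoromethanesulfonate | COCOc1cc(C)c(Cl)c(OS(=O)(=O)C(F)(F)F)c1C | intermediate
9 | 9-[(3S,6E,10E)-3-hydroxy-3,7,11,15-tetramethylhexadeca-6,10,14-trien-1-yl]-9-borabicyclo[3.3.1]nonane (same spatial arrangement as 4, descriptor changed by ranking) | C1CC2CCCC(C1)B2CC[C@](C)(O)CC/C=C(C)/CC/C=C(C)/CCC=C(C)C | intermediate
10 | (3R,6E,10E)-1-[2-chloro-5-(methoxymethoxy)-3,6-dimethylphenyl]-3,7,11,15-tetramethylhexadeca-6,10,14-trien-3-ol | COCOc1cc(C)c(Cl)c(CC[C@](C)(O)CC/C=C(C)/CC/C=C(C)/CCC=C(C)C)c1C | intermediate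
11 | (R)-beta-tocotrienol methoxymethyl ether | COCOc1cc(C)c2O[C@](C)(CC/C=C(C)/CC/C=C(C)/CCC=C(C)C)CCc2c1C | intermediate
12 | (R)-beta-tocotrienol | CC(C)=CCC/C(C)=C/CC/C(C)=C/CC[C@]1(C)CCc2c(C)c(O)cc(C)c2O1 | target

**Step count**
Total steps: 9. Longest linear sequence: 6 steps (1, 2, 3, 7, 8, 9, or equally 4, 5, 6, 7, 8, 9).

**Steps most likely to fail**

Step 8. Insertion into the electron-rich, doubly ortho-substituted C8a–Cl bond and the following C–O reductive elimination may be slow. Hydrodechlorination and catalyst decay could then overtake ring closure.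

The fallback re-polarises the arene instead of retuning the catalyst. It sets out from 7 and returns at 12.
- Phenol 7 is acylated with pivaloyl chloride and Et3N to give 4-chloro-2,5-dimethyl-3-[(trifluoromethyl)sulfonyloxy]phenyl pivalate F1.
- Coupling of F1 with borane 9 as in step 7 gives 4-chloro-3-[(3R,6E,10E)-3-hydroxy-3,7,11,15-tetramethylhexadeca-6,10,14-trien-1-yl]-2,5-dimethylphenyl pivalate F2.
- The group para to the chloride is now an acceptor ester instead of a donor acetal, which should help both insertion and reductive elimination.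
- The same type of palladium-catalysed closure, with K3PO4 as the milder base, gives (R)-beta-tocotrienyl pivalate F3.
- LiAlH4 in THF at 0 °C then releases 12 without any acid.

Step 7. Coupling at a triflate flanked by methyl and chlorine may be sluggish. Base-induced S–O cleavage of the triflate and protodeboronation would then compete, and a more active ligand would erode the triflate-over-chloride selectivity.

The fallback replaces the boron and base manifold by a base-free Negishi coupling. It sets out from 2 and 8 and returns at 10.
- NaAlH2(OCH2CH2OMe)2 in THF opens 2 at C2 to give (3R,6E,10E)-3,7,11,15-tetramethylhexadeca-6,10,14-triene-1,3-diol F4.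
- I2, PPh3 and imidazole convert the primary hydroxyl alone, giving (3R,6E,10E)-1-iodo-3,7,11,15-tetramethylhexadeca-6,10,14-trien-3-ol F5.
- TESOTf and 2,6-lutidine give its triethylsilyl ether F6.
- LiCl-promoted zinc insertion in THF gives the alkylzinc iodide F7.
- F7 couples with 8 under PdCl2(dppf) in THF at 60 °C to give the triethylsilyl ether of 10, F8.
- Bu4NF then frees 10.

Step 5. Para versus ortho discrimination may be incomplete, or a second chlorination may occur, which would contaminate 7 with isomers.

The fallback moves the regiochemical decision from C–Cl formation to differentiation of the two oxygens. It sets out from 5 and returns at 8.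
- 5 is chlorinated first with SO2Cl2. Its two open ring positions are equivalent, so only 4-chloro-2,5-dimethylbenzene-1,3-diol F9 can form as the monochloride.
- One hydroxyl of F9 is crowded between methyl and chlorine and hydrogen-bonded to chlorine. One equivalent of MOMCl with iPr2NEt should therefore take the open hydroxyl and give 2-chloro-5-(methoxymethoxy)-3,6-dimethylphenol F10.
- Tf2O and pyridine then convert the hindered phenol into 8.

**Further compounds**
F1 | step 8 | 4-chloro-2,5-dimethyl-3-[(trifluoromethyl)sulfonyloxy]phenyl pivalate | CC(C)(C)C(=O)Oc1cc(C)c(Cl)c(OS(=O)(=O)C(F)(F)F)c1C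
F2 | step 8 | 4-chloro-3-[(3R,6E,10E)-3-hydroxy-3,7,11,15-tetramethylhexadeca-6,10,14-trien-1-yl]-2,5-dimethylphenyl pivalate | CC(C)(C)C(=O)Oc1cc(C)c(Cl)c(CC[C@](C)(O)CC/C=C(C)/CC/C=C(C)/CCC=C(C)C)c1C
F3 | step 8 | (R)-beta-tocotrienyl pivalate | CC(C)(C)C(=O)Oc1cc(C)c2O[C@](C)(CC/C=C(C)/CC/C=C(C)/CCC=C(C)C)CCc2c1C
F4 | step 7 | (3R,6E,10E)-3,7,11,15-tetramethylhexadeca-6,10,14-triene-1,3-diol | OCC[C@](C)(O)CC/C=C(C)/CC/C=C(C)/CCC=C(C)C
F5 | step 7 | (3R,6E,10E)-1-iodo-3,7,11,15-tetramethylhexadeca-6,10,14-trien-3-ol | ICC[C@](C)(O)CC/C=C(C)/CC/C=C(C)/CCC=C(C)C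
F6 | step 7 | triethylsilyl ether of F5 | ICC[C@](C)(O[Si](CC)(CC)CC)CC/C=C(C)/CC/C=C(C)/CCC=C(C)C
F7 | step 7 | alkylzinc iodide from F6 | I[Zn]CC[C@](C)(O[Si](CC)(CC)CC)CC/C=C(C)/CC/C=C(C)/CCC=C(C)C
F8 | step 7 | triethylsilyl ether of 10 | COCOc1cc(C)c(Cl)c(CC[C@](C)(O[Si](CC)(CC)CC)CC/C=C(C)/CC/C=C(C)/CCC=C(C)C)c1C
F9 | step 5 | 4-chloro-2,5-dimethylbenzene-1,3-diol | Cc1cc(O)c(C)c(O)c1Cl
F10 | step 5 | 2-chloro-5-(methoxymethoxy)-3,6-dimethylphenol | COCOc1cc(C)c(Cl)c(O)c1C
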